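A direct plan would fix the diaryl ether first, by SNAr of the syringaldehyde phenoxide on methyl 4-fluorobenzoate (aldehyde A1), and then grow the two flavones on it in turn.
Dakin oxidation, C-acetylation, chalcone formation and I2/DMSO cyclisation would give the lower flavone; homologation of its benzoic acid to β-keto ester A2 and a melt of A2 with phloroglucinol would give the upper 5,7-dihydroxychromone A3.
7-O-Methylation to A4 and BCl3 cleavage of the 5''-methyl and 4'''-benzyl ethers would finish it.
Weakest would be the phloroglucinol melt near 250 °C: chromone-versus-coumarin closure and single-versus-multiple acylation would be left to chance on the most advanced material.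
Next would come the formyl-to-hydroxyl-to-acetyl and acid-to-keto-ester adjustments: about four steps that would add no ring and no skeletal bond of the target.
Last would be the closing Lewis-acid cleavage, which would have to remove one of three aryl methyl ethers and a benzyl group, and nothing else, on the final intermediate.

**Plan of the new route**
The target is the formal dehydro-dimer of one flavone, genkwanin: rings A/C/B and rings A''/C''/B'' are the same 5-hydroxy-7-methoxy-2-(4-oxyphenyl)chromone, joined from O4' of one copy to C6'' of the other.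
The retrosynthesis cuts only the C6''–O bond. No ring is built, since both tricyclic halves are bought as apigenin, and the ether becomes the last skeletal bond instead of the first.
The feature that allows this: on ring A'' the chelated 5''-OH is the only free hydroxyl and C6''–H its only free ortho position, so an iodine electrophile goes to C6''. On the partner, O4'–H on ring B is the only non-chelated hydroxyl, so it alone is arylated.
One methylation of the most acidic hydroxyl of apigenin sets both 7-methyl ethers and the 5-hydroxyls are never methylated, so neither a thermal pyranone annulation nor a selective demethylation occurs; two benzyl groups leave by hydrogenolysis.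

Key step: step 5

Remark: apigenin is taken as the purchased starting material; genkwanin (2) is also an article of commerce, and buying it would only remove step 1.

Step 1
Reactants: 1 apigenin (5,7-dihydroxy-2-(4-hydroxyphenyl)-4H-chromen-4-one)
Product: 2 genkwanin (5-hydroxy-2-(4-hydroxyphenyl)-7-methoxy-4H-chromen-4-one)
Conditions: MeI (1.05 equiv), K2CO3 (1.0 equiv), DMF, 0 °C to rt
Reagents that add atoms: iodomethane, CI
Why: Williamson O-methylation: O7–H, para to the C4 carbonyl, is the most acidic hydroxyl of apigenin, so one equivalent of carbonate should ionise it alone, while O5–H is held in the hydrogen bond to the carbonyl and the less acidic O4'–H stays protonated.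

Step 2
Reactants: 2 genkwanin
Product: 3 2-[4-(benzyloxy)phenyl]-5-hydroxy-7-methoxy-4H-chromen-4-one
Conditions: BnBr (1.1 equiv), K2CO3 (1.5 equiv), DMF, rt
Reagents that add atoms: benzyl bromide, BrCc1ccccc1
Why: Williamson O-benzylation: with O7 capped, O4'–H is the only non-chelated phenol of 2, and the chelated O5–H should not alkylate under carbonate at room temperature.

Step 3
Reactants: 3 2-[4-(benzyloxy)phenyl]-5-hydroxy-7-methoxy-4H-chromen-4-one
Product: 4 2-[4-(benzyloxy)phenyl]-5-hydroxy-6-iodo-7-methoxy-4H-chromen-4-one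
Conditions: BnMe3N·ICl2 (1.1 equiv), CaCO3 (3 equiv), CH2Cl2/MeOH (5:2), rt, dark
Reagents that add atoms: benzyltrimethylammonium dichloroiodate, C[N+](C)(C)Cc1ccccc1.Cl[I-]Cl
Why: Electrophilic aromatic iodination of a phenol by dichloroiodate: under buffered conditions the reagent iodinates free phenols and leaves aryl ethers such as ring B alone, and with 5-hydroxy-7-alkoxyflavones it is known to enter at C6, ortho to the chelated hydroxyl and between the two oxygen substituents, not at C8.

Step 4
Reactants: 4 2-[4-(benzyloxy)phenyl]-5-hydroxy-6-iodo-7-methoxy-4H-chromen-4-one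
Product: 5 5-(benzyloxy)-2-[4-(benzyloxy)phenyl]-6-iodo-7-methoxy-4H-chromen-4-one
Conditions: BnBr (2 equiv), K2CO3 (3 equiv), Bu4NI (cat.), DMF, 60 °C
Reagents that add atoms: benzyl bromide, BrCc1ccccc1
Why: Williamson O-benzylation of the chelated, iodine-flanked 5-OH under forcing carbonate conditions; it removes the ortho hydroxyl that would make ring A an electron-rich phenoxide and bind copper in step 5, and benzyl is chosen so that both protecting groups fall in one hydrogenolysis.

Step 5
Reactants: 5 5-(benzyloxy)-2-[4-(benzyloxy)phenyl]-6-iodo-7-methoxy-4H-chromen-4-one; 2 genkwanin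
Product: 6 5-(benzyloxy)-2-[4-(benzyloxy)phenyl]-6-[4-(5-hydroxy-7-methoxy-4-oxo-4H-chromen-2-yl)phenoxy]-7-methoxy-4H-chromen-4-one
Conditions: 2 (1.5 equiv), CuI (20 mol%), picolinic acid (40 mol%), K3PO4 (3 equiv), DMSO, 90 °C, argon
Reagents that add atoms: none
Why: Ullmann-type diaryl ether synthesis: the 4'-phenoxide of 2 binds picolinate-ligated monovalent copper, the cuprous phenoxide inserts into the C6–I bond of 5 (oxidative addition to a trivalent copper aryl phenoxide, or iodine-atom transfer), and C–O reductive elimination forms the C6''–O4' bond and returns monovalent copper. The closest known reaction type is the CuI/picolinic acid/K3PO4/DMSO etherification of 2,6-disubstituted aryl iodides with phenols, here possibly helped by the two ortho oxygen atoms (O5'' benzyl, O7'' methyl), which can pre-coordinate copper. No ring is closed and no stereocentre is formed; the step makes the one skeletal bond that links the two bought flavone ring systems. Three selectivities are needed: the site on ring A'' is fixed as C6'' by the iodine placed in step 3, and with O5'' benzylated and no acid present ring C'' cannot open and reclose to an 8''-linked isomer; of the two hydroxyls of 2 only O4' should be arylated, because O5–H is locked in the six-membered hydrogen bond to the C4 carbonyl; and oligomerisation is excluded because 5 has no free hydroxyl and 2 no halogen. An excess of the cheap phenol 2 should offset the low nucleophilicity of a phenoxide para to the chromone and the slow insertion into the electron-rich, doubly flanked iodide.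

Step 6
Reactants: 6 5-(benzyloxy)-2-[4-(benzyloxy)phenyl]-6-[4-(5-hydroxy-7-methoxy-4-oxo-4H-chromen-2-yl)phenoxy]-7-methoxy-4H-chromen-4-one
Product: 7 5-hydroxy-2-(4-{[5-hydroxy-2-(4-hydroxyphenyl)-7-methoxy-4-oxo-4H-chromen-6-yl]oxy}phenyl)-7-methoxy-4H-chromen-4-one (CNP0251572.0)
Conditions: H2 (1 atm), Pd/C (10% Pd), THF/MeOH, rt
Reagents that add atoms: none
Why: Heterogeneous hydrogenolysis of benzyl aryl ethers on zerovalent palladium: both O–CH2Ph bonds should be cleaved to toluene, whereas the methyl ethers, the diaryl ether and the vinylogous-ester C2=C3 bonds of the two chromones should not be reduced at one atmosphere and room temperature if the reaction is stopped after uptake of two equivalents of hydrogen.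

**Compound list**
1 | apigenin (5,7-dihydroxy-2-(4-hydroxyphenyl)-4H-chromen-4-one) | O=c1cc(-c2ccc(O)cc2)oc2cc(O)cc(O)c12 | starting material
2 | genkwanin (5-hydroxy-2-(4-hydroxyphenyl)-7-methoxy-4H-chromen-4-one) | COc1cc(O)c2c(=O)cc(-c3ccc(O)cc3)oc2c1 | intermediate
3 | 2-[4-(benzyloxy)phenyl]-5-hydroxy-7-methoxy-4H-chromen-4-one | COc1cc(O)c2c(=O)cc(-c3ccc(OCc4ccccc4)cc3)oc2c1 | intermediate
4 | 2-[4-(benzyloxy)phenyl]-5-hydroxy-6-iodo-7-methoxy-4H-chromen-4-one | COc1cc2oc(-c3ccc(OCc4ccccc4)cc3)cc(=O)c2c(O)c1I | intermediate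
5 | 5-(benzyloxy)-2-[4-(benzyloxy)phenyl]-6-iodo-7-methoxy-4H-chromen-4-one | COc1cc2oc(-c3ccc(OCc4ccccc4)cc3)cc(=O)c2c(OCc5ccccc5)c1I | intermediate (key-step precursor)
6 | 5-(benzyloxy)-2-[4-(benzyloxy)phenyl]-6-[4-(5-hydroxy-7-methoxy-4-oxo-4H-chromen-2-yl)phenoxy]-7-methoxy-4H-chromen-4-one | COc1cc(O)c2c(=O)cc(-c3ccc(Oc4c(OC)cc5oc(-c6ccc(OCc7ccccc7)cc6)cc(=O)c5c4OCc8ccccc8)cc3)oc2c1 | intermediate (key-step product)
7 | 5-hydroxy-2-(4-{[5-hydroxy-2-(4-hydroxyphenyl)-7-methoxy-4-oxo-4H-chromen-6-yl]oxy}phenyl)-7-methoxy-4H-chromen-4-one (CNP0251572.0; no stereocentres) | COc1cc(O)c2c(=O)cc(-c3ccc(Oc4c(OC)cc5oc(-c6ccc(O)cc6)cc(=O)c5c4O)cc3)oc2c1 | target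

**Step count and risks**
Total step count: 6. Longest linear sequence: 6 steps (1 to 7); compound 2 enters twice, as precursor of 5 and as coupling partner in step 5.

Steps most likely to fail:

Step 5. Insertion of copper into the electron-rich, doubly ortho-substituted C6–I bond may be slower than protodeiodination, and the 5-hydroxy-4-oxo chelate of 2 may hold back the copper. The fallback reverses the polarity of the union; it sets out from 5 and 2 and returns at 6. Miyaura borylation of 5 (B2pin2, PdCl2(dppf), KOAc, dioxane, 90 °C) would give 5-(benzyloxy)-2-[4-(benzyloxy)phenyl]-7-methoxy-6-(4,4,5,5-tetramethyl-1,3,2-dioxaborolan-2-yl)-4H-chromen-4-one F1. Oxidation (NaBO3·4H2O, THF/H2O, rt) would give the hindered but electron-rich phenol 5-(benzyloxy)-2-[4-(benzyloxy)phenyl]-6-hydroxy-7-methoxy-4H-chromen-4-one F2. Compound 2 would be sulfonylated at its non-chelated O4' (PhNTf2, K2CO3, DMF, rt) to 4-(5-hydroxy-7-methoxy-4-oxo-4H-chromen-2-yl)phenyl trifluoromethanesulfonate F3. Palladium-catalysed C–O coupling of F2 with the electron-poor triflate F3 (Pd(OAc)2, 2-di-tert-butylphosphino-2',4',6'-triisopropylbiphenyl, K3PO4, toluene, 100 °C) would then form the O–C4' bond in place of the C6''–O bond and give 6.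

Step 1. Alkylation at O4' in place of O7, and a second alkylation at O4', may consume apigenin as the phenoxides equilibrate. The fallback differentiates the hydroxyls by protecting groups; it sets out from 1 and returns at 2. Peracetylation (Ac2O, pyridine, rt) would give 4-[5,7-bis(acetyloxy)-4-oxo-4H-chromen-2-yl]phenyl acetate F4. Chemoselective thiolysis of the most activated 7-O-acetyl group (PhSH, imidazole, N-methylpyrrolidone, 0 °C) would give 4-[5-(acetyloxy)-7-hydroxy-4-oxo-4H-chromen-2-yl]phenyl acetate F5. Mitsunobu methylation of the single free hydroxyl (MeOH, PPh3, DIAD, THF, 0 °C to rt) would give 4-[5-(acetyloxy)-7-methoxy-4-oxo-4H-chromen-2-yl]phenyl acetate F6, and methanolysis of both acetates (K2CO3, MeOH, rt) would give 2.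

Step 6. Hydrogen may add to the C2=C3 or C2''=C3'' bond once the benzyl groups have gone, or the sparingly soluble biflavone may coat the catalyst and stop the cleavage half-way. The fallback uses no hydrogen; it sets out from 6 and returns at 7. Lewis-acid debenzylation with BCl3 and pentamethylbenzene as benzyl-cation trap (CH2Cl2, −78 to 0 °C, then MeOH) should cleave both benzyl ethers and leave the non-chelated 7- and 7''-methyl ethers; it makes no new compound (F0).

**Further compounds**
F1 | step 5 | 5-(benzyloxy)-2-[4-(benzyloxy)phenyl]-7-methoxy-6-(4,4,5,5-tetramethyl-1,3,2-dioxaborolan-2-yl)-4H-chromen-4-one | COc1cc2oc(-c3ccc(OCc4ccccc4)cc3)cc(=O)c2c(OCc5ccccc5)c1B6OC(C)(C)C(C)(C)O6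
F2 | step 5 | 5-(benzyloxy)-2-[4-(benzyloxy)phenyl]-6-hydroxy-7-methoxy-4H-chromen-4-one | COc1cc2oc(-c3ccc(OCc4ccccc4)cc3)cc(=O)c2c(OCc5ccccc5)c1O
F3 | step 5 | 4-(5-hydroxy-7-methoxy-4-oxo-4H-chromen-2-yl)phenyl trifluoromethanesulfonate | COc1cc(O)c2c(=O)cc(-c3ccc(OS(=O)(=O)C(F)(F)F)cc3)oc2c1
F4 | step 1 | 4-[5,7-bis(acetyloxy)-4-oxo-4H-chromen-2-yl]phenyl acetate | CC(=O)Oc1ccc(cc1)-c1cc(=O)c2c(OC(C)=O)cc(OC(C)=O)cc2o1
F5 | step 1 | 4-[5-(acetyloxy)-7-hydroxy-4-oxo-4H-chromen-2-yl]phenyl acetate | CC(=O)Oc1ccc(cc1)-c1cc(=O)c2c(OC(C)=O)cc(O)cc2o1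
F6 | step 1 | 4-[5-(acetyloxy)-7-methoxy-4-oxo-4H-chromen-2-yl]phenyl acetate | CC(=O)Oc1ccc(cc1)-c1cc(=O)c2c(OC(C)=O)cc(OC)cc2o1
F0 | step 6 | none | none
A1 | direct plan | methyl 4-(4-formyl-2,6-dimethoxyphenoxy)benzoate | COC(=O)c1ccc(Oc2c(OC)cc(C=O)cc2OC)cc1
A2 | direct plan | ethyl 3-[4-({2-[4-(benzyloxy)phenyl]-5,7-dimethoxy-4-oxo-4H-chromen-6-yl}oxy)phenyl]-3-oxopropanoate | CCOC(=O)CC(=O)c1ccc(Oc2c(OC)cc3oc(-c4ccc(OCc5ccccc5)cc4)cc(=O)c3c2OC)cc1
A3 | direct plan | 2-[4-({2-[4-(benzyloxy)phenyl]-5,7-dimethoxy-4-oxo-4H-chromen-6-yl}oxy)phenyl]-5,7-dihydroxy-4H-chromen-4-one | Oc1cc(O)c2c(=O)cc(-c3ccc(Oc4c(OC)cc5oc(-c6ccc(OCc7ccccc7)cc6)cc(=O)c5c4OC)cc3)oc2c1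
A4 | direct plan | 2-[4-({2-[4-(benzyloxy)phenyl]-5,7-dimethoxy-4-oxo-4H-chromen-6-yl}oxy)phenyl]-5-hydroxy-7-methoxy-4H-chromen-4-one | COc1cc(O)c2c(=O)cc(-c3ccc(Oc4c(OC)cc5oc(-c6ccc(OCc7ccccc7)cc6)cc(=O)c5c4OC)cc3)oc2c1
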